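**Retrosynthetic overview**

1. Target 25 ⇒ bromoalkene 21 + alkenyl boronate 24 (Suzuki, C11–C12). The side-chain diene is installed last because it would compete with the ring diene for singlet oxygen.
2. 21 ⇒ (3E,5E)-dienoic acid 18 by a one-flask oxygenation cascade that mirrors the presumed biogenesis (O2 capture by the polyketide dienoic acid, then lactonisation).
3. 18 ⇒ alkynol 4 by two Zr-catalysed methylaluminations (Negishi coupling with iodide 8 for the ring diene; bromination for the C10=C11 handle), separated by a triflate/acetylide homologation.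
4. 4 ⇒ Evans propargylation of 1, which sets C8.
5. Ring order: 1,2-dioxene first (C3–O and C6–O by [4+2]), γ-lactone second (C4–O).

Assumption: chain numbering C1 (lactone C=O) to C14 (benzylic CH2) is used in the text, in which the target is 3S,4S,6R,8R; reagents and catalysts are used as bought.

**Route**

Step 1
Reactants: 1 (R)-4-benzyl-3-propionyloxazolidin-2-one; 2 propargyl bromide
Product: 3 (R)-4-benzyl-3-[(S)-2-methylpent-4-ynoyl]oxazolidin-2-one
Conditions: NaHMDS, THF, −78 °C; then 2, −78 → −40 °C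
Reagents that add atoms: none
Why: Evans asymmetric alkylation: the chelated Z-sodium enolate is alkylated on the face opposite the benzyl group, which sets C8 (dr ≥ 95:5, minor isomer removed on silica).

Step 2
Reactants: 3 (R)-4-benzyl-3-[(S)-2-methylpent-4-ynoyl]oxazolidin-2-one
Product: 4 (S)-2-methylpent-4-yn-1-ol
Conditions: LiBH4, MeOH (1 equiv), Et2O, 0 °C
Reagents that add atoms: none
Why: Reductive cleavage of the N-acyl oxazolidinone by borohydride releases the primary alcohol without epimerising C8.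

Step 3
Reactants: 5 pent-3-yn-1-ol
Product: 6 tert-butyldimethyl(pent-3-yn-1-yloxy)silane
Conditions: TBSCl, imidazole, CH2Cl2, rt
Reagents that add atoms: tert-butyldimethylsilyl chloride, CC(C)(C)[Si](C)(C)Cl
Why: Standard silyl ether protection, needed so that only one hydroxyl is free at the triflation in step 6.

Step 4
Reactants: 6 tert-butyldimethyl(pent-3-yn-1-yloxy)silane
Product: 8 (E)-tert-butyl[(4-iodopent-3-en-1-yl)oxy]dimethylsilane, via alkenylzirconocene 7 (not isolated)
Conditions: Cp2Zr(H)Cl (2 equiv), THF, 50 °C; then I2, 0 °C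
Reagents that add atoms: iodine, II
Why: Schwartz hydrozirconation (syn H–Zr addition) equilibrates under excess reagent to the less hindered alkenylzirconium with Zr on the methyl-bearing carbon, and iodinolysis with retention gives the E-iodide.

Step 5
Reactants: 4 (S)-2-methylpent-4-yn-1-ol; 8 (E)-tert-butyl[(4-iodopent-3-en-1-yl)oxy]dimethylsilane
Product: 10 (2S,4E,6E)-9-[(tert-butyldimethylsilyl)oxy]-2,4,6-trimethylnona-4,6-dien-1-ol, via alkenylalane 9 (not isolated)
Conditions: Me3Al (3 equiv), Cp2ZrCl2 (0.25 equiv), CH2Cl2, 0 °C → rt; then 8, ZnCl2 (cat.), Pd(PPh3)4 (5 mol %), THF, rt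
Reagents that add atoms: trimethylaluminium, C[Al](C)C
Why: Negishi Zr-catalysed carboalumination adds Me–Al syn across the terminal alkyne and the alkenylalane then undergoes Pd/Zn-catalysed Negishi cross-coupling with 8, both with retention, giving the (4E,6E)-diene while the alcohol rides as its aluminium alkoxide and C8 is untouched.

Step 6
Reactants: 10 (2S,4E,6E)-9-[(tert-butyldimethylsilyl)oxy]-2,4,6-trimethylnona-4,6-dien-1-ol; 11 lithium (trimethylsilyl)acetylide
Product: 13 tert-butyldimethyl{[(3E,5E,8S)-4,6,8-trimethyl-11-(trimethylsilyl)undeca-3,5-dien-10-yn-1-yl]oxy}silane, via primary triflate 12 (not isolated)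
Conditions: Tf2O, 2,6-lutidine, CH2Cl2, −78 °C; then 11, THF/DMPU, −78 → 0 °C
Reagents that add atoms: none
Why: Triflation followed by SN2 alkynylation of the primary triflate adds C10–C11 without touching the β-stereocentre.

Step 7
Reactants: 13 tert-butyldimethyl{[(3E,5E,8S)-4,6,8-trimethyl-11-(trimethylsilyl)undeca-3,5-dien-10-yn-1-yl]oxy}silane
Product: 14 (3E,5E,8R)-4,6,8-trimethylundeca-3,5-dien-10-yn-1-ol
Conditions: TBAF (2.5 equiv), THF, 0 °C → rt
Reagents that add atoms: none
Why: Fluoride-mediated desilylation removes the O-TBS and C-TMS groups in one operation (the descriptor at C8 changes by CIP priority only).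

Step 8
Reactants: 14 (3E,5E,8R)-4,6,8-trimethylundeca-3,5-dien-10-yn-1-ol
Product: 16 (3E,5E,8S,10E)-11-bromo-4,6,8,10-tetramethylundeca-3,5,10-trien-1-ol, via alkenylalane 15 (not isolated)
Conditions: Me3Al (3 equiv), Cp2ZrCl2 (0.25 equiv), CH2Cl2, 0 °C → rt; then NBS, THF, −78 → −20 °C
Reagents that add atoms: trimethylaluminium, C[Al](C)C; N-bromosuccinimide, O=C1CCC(=O)N1Br
Why: A second Negishi carboalumination (alcohol as aluminium alkoxide, remote diene inert) followed by bromodealumination with retention gives the E-bromoalkene, a handle that tolerates singlet oxygen, iodine and tin hydride.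

Step 9
Reactants: 16 (3E,5E,8S,10E)-11-bromo-4,6,8,10-tetramethylundeca-3,5,10-trien-1-ol
Product: 18 (3E,5E,8S,10E)-11-bromo-4,6,8,10-tetramethylundeca-3,5,10-trienoic acid, via aldehyde 17 (not isolated)
Conditions: TEMPO (0.2 equiv), PhI(OAc)2 (2.2 equiv), MeCN/H2O, 0 °C → rt
Reagents that add atoms: water, O
Why: TEMPO/PhI(OAc)2 oxidation through the aldehyde hydrate gives the β,γ-unsaturated acid under near-neutral conditions that do not move the C3=C4 bond into conjugation.

Step 10
Reactants: 18 (3E,5E,8S,10E)-11-bromo-4,6,8,10-tetramethylundeca-3,5,10-trienoic acid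
Product: 21 (3R,4aS,7aS)-3-[(2R,4E)-5-bromo-2,4-dimethylpent-4-en-1-yl]-3,4a-dimethyltetrahydro-3H-furo[3,2-c][1,2]dioxin-6(4H)-one, via dioxene acid 19 (not isolated), via iodolactone 20 (not isolated)
Conditions: O2, TPP (1 mol %), CH2Cl2, −20 °C, 590 nm LEDs; Ar purge; MeCN, solid NaHCO3, I2 (1.5 equiv), 0 °C, dark; then Bu3SnH (3 equiv, first portion discharges residual I2), Et3B (0.3 equiv)/air, 0 °C
Reagents that add atoms: oxygen, O=O
Why: Proposed new method: a one-flask telescoping on the free acid of three individually known reactions (dye-sensitised diene endoperoxidation, iodolactonisation, stannane deiodination), in which singlet oxygen adds suprafacially by [4+2] to the s-cis (3E,5E)-diene and so places CH2CO2H (C3) and the C7 chain (C6) cis in 19, the carboxylate then attacks C4 5-exo and anti to the iodonium on the face of its own tether to give the cis-fused lactone (C4) of 20, and Bu3SnH finally removes the C5 iodide by a radical chain (the ring-held β-peroxy radical cannot reach the collinear geometry for epoxide-forming O–O cleavage and the bromoalkene reacts far more slowly than the alkyl iodide); C8 gives no facial control, so 21 forms about 1:1 with its (3S,4aR,7aR) diastereomer, which is removed by chromatography.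

Step 11
Reactants: 22 allylbenzene; 23 isopropenylboronic acid pinacol ester
Product: 24 (Z)-4,4,5,5-tetramethyl-2-(4-phenylbut-2-en-2-yl)-1,3,2-dioxaborolane
Conditions: Hoveyda–Grubbs II (5 mol %), 23 (3 equiv), 1,4-benzoquinone (10 mol %), CH2Cl2, 40 °C
Reagents that add atoms: none
Why: Ru-catalysed olefin cross-metathesis of the 1,1-disubstituted vinyl boronate with a terminal alkene gives the trisubstituted alkenyl boronate with Bpin trans to the benzyl CH2 (Z isomer), with no regiochemical ambiguity.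

Step 12
Reactants: 21 (3R,4aS,7aS)-3-[(2R,4E)-5-bromo-2,4-dimethylpent-4-en-1-yl]-3,4a-dimethyltetrahydro-3H-furo[3,2-c][1,2]dioxin-6(4H)-one; 24 (Z)-4,4,5,5-tetramethyl-2-(4-phenylbut-2-en-2-yl)-1,3,2-dioxaborolane
Product: 25 (3R,4aS,7aS)-3,4a-dimethyl-3-[(2R,4E,6E)-2,4,6-trimethyl-8-phenylocta-4,6-dien-1-yl]tetrahydro-3H-furo[3,2-c][1,2]dioxin-6(4H)-one (target)
Conditions: SPhos Pd G3 (5 mol %), K3PO4 (0.5 M aq, 2 equiv), THF, rt, degassed; work-up at pH 4
Reagents that add atoms: none
Why: Suzuki–Miyaura coupling proceeds with retention at both sp2 carbons to give the (10E,12E)-diene, and room temperature, weak aqueous base and a mildly acidic work-up (which re-closes any opened lactone) spare the dialkyl peroxide.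

**Compound list**

1 | (R)-4-benzyl-3-propionyloxazolidin-2-one | CCC(=O)N1[C@H](Cc2ccccc2)COC1=O | starting material
2 | propargyl bromide | C#CCBr | starting material
3 | (R)-4-benzyl-3-[(S)-2-methylpent-4-ynoyl]oxazolidin-2-one | C#CC[C@H](C)C(=O)N1[C@H](Cc2ccccc2)COC1=O | intermediate
4 | (S)-2-methylpent-4-yn-1-ol | C#CC[C@H](C)CO | intermediate
5 | pent-3-yn-1-ol | CC#CCCO | starting material
6 | tert-butyldimethyl(pent-3-yn-1-yloxy)silane | CC#CCCO[Si](C)(C)C(C)(C)C | intermediate
7 | (E)-[5-(tert-butyldimethylsilyloxy)pent-2-en-2-yl]zirconocene chloride | C/C(=C\CCO[Si](C)(C)C(C)(C)C)[Zr](Cl)(C1C=CC=C1)C1C=CC=C1 | intermediate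
8 | (E)-tert-butyl[(4-iodopent-3-en-1-yl)oxy]dimethylsilane | C/C(I)=C\CCO[Si](C)(C)C(C)(C)C | intermediate
9 | (S,E)-[5-(dimethylaluminiooxy)-2,4-dimethylpent-1-en-1-yl]dimethylalane | C[Al](C)/C=C(\C)C[C@H](C)CO[Al](C)C | intermediate
10 | (2S,4E,6E)-9-[(tert-butyldimethylsilyl)oxy]-2,4,6-trimethylnona-4,6-dien-1-ol | OC[C@@H](C)C/C(C)=C/C(C)=C/CCO[Si](C)(C)C(C)(C)C | intermediate
11 | lithium (trimethylsilyl)acetylide | [Li]C#C[Si](C)(C)C | starting material
12 | (2S,4E,6E)-9-[(tert-butyldimethylsilyl)oxy]-2,4,6-trimethylnona-4,6-dien-1-yl triflate | FC(F)(F)S(=O)(=O)OC[C@@H](C)C/C(C)=C/C(C)=C/CCO[Si](C)(C)C(C)(C)C | intermediate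
13 | tert-butyldimethyl{[(3E,5E,8S)-4,6,8-trimethyl-11-(trimethylsilyl)undeca-3,5-dien-10-yn-1-yl]oxy}silane | C[Si](C)(C)C#CC[C@@H](C)C/C(C)=C/C(C)=C/CCO[Si](C)(C)C(C)(C)C | intermediate
14 | (3E,5E,8R)-4,6,8-trimethylundeca-3,5-dien-10-yn-1-ol | C#CC[C@@H](C)C/C(C)=C/C(C)=C/CCO | intermediate
15 | alkenylalane of 14 (C11–AlMe2, O–AlMe2) | C[Al](C)/C=C(\C)C[C@@H](C)C/C(C)=C/C(C)=C/CCO[Al](C)C | intermediate
16 | (3E,5E,8S,10E)-11-bromo-4,6,8,10-tetramethylundeca-3,5,10-trien-1-ol | Br/C=C(\C)C[C@@H](C)C/C(C)=C/C(C)=C/CCO | intermediate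
17 | (3E,5E,8S,10E)-11-bromo-4,6,8,10-tetramethylundeca-3,5,10-trienal | Br/C=C(\C)C[C@@H](C)C/C(C)=C/C(C)=C/CC=O | intermediate
18 | (3E,5E,8S,10E)-11-bromo-4,6,8,10-tetramethylundeca-3,5,10-trienoic acid | Br/C=C(\C)C[C@@H](C)C/C(C)=C/C(C)=C/CC(=O)O | intermediate
19 | 2-{(3S,6R)-6-[(2R,4E)-5-bromo-2,4-dimethylpent-4-en-1-yl]-4,6-dimethyl-3,6-dihydro-1,2-dioxin-3-yl}acetic acid | Br/C=C(\C)C[C@@H](C)C[C@]1(C)C=C(C)[C@H](CC(=O)O)OO1 | intermediate
20 | (3R,4S,4aR,7aS)-3-[(2R,4E)-5-bromo-2,4-dimethylpent-4-en-1-yl]-4-iodo-3,4a-dimethyltetrahydro-3H-furo[3,2-c][1,2]dioxin-6(4H)-one | Br/C=C(\C)C[C@@H](C)C[C@]1(C)[C@@H](I)[C@]2(C)OC(=O)C[C@@H]2OO1 | intermediate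
21 | (3R,4aS,7aS)-3-[(2R,4E)-5-bromo-2,4-dimethylpent-4-en-1-yl]-3,4a-dimethyltetrahydro-3H-furo[3,2-c][1,2]dioxin-6(4H)-one | Br/C=C(\C)C[C@@H](C)C[C@]1(C)C[C@]2(C)OC(=O)C[C@@H]2OO1 | intermediate
22 | allylbenzene | C=CCc1ccccc1 | starting material
23 | isopropenylboronic acid pinacol ester | CC(=C)B1OC(C)(C)C(C)(C)O1 | starting material
24 | (Z)-4,4,5,5-tetramethyl-2-(4-phenylbut-2-en-2-yl)-1,3,2-dioxaborolane | C/C(B1OC(C)(C)C(C)(C)O1)=C\Cc1ccccc1 | intermediate
25 | (3R,4aS,7aS)-3,4a-dimethyl-3-[(2R,4E,6E)-2,4,6-trimethyl-8-phenylocta-4,6-dien-1-yl]tetrahydro-3H-furo[3,2-c][1,2]dioxin-6(4H)-one | CC(=C\Cc1ccccc1)/C=C(\C)C[C@@H](C)C[C@]1(C)C[C@]2(C)OC(=O)C[C@@H]2OO1 | target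

**Step count**

Total steps: 12. Longest linear sequence: 9 (steps 1, 2, 5, 6, 7, 8, 9, 10, 12).

**Steps most likely to fail, with fallbacks**

Step 9 (oxidation to the skipped dienoic acid). The β,γ-unsaturated aldehyde 17 or acid 18 may slip into conjugation. The fallback inverts the order of oxidation and peroxide formation. It sets out from 16, which is photo-oxygenated directly (O2, TPP, CH2Cl2, −20 °C) to the dioxene alcohol 2-{(3S,6R)-6-[(2R,4E)-5-bromo-2,4-dimethylpent-4-en-1-yl]-4,6-dimethyl-3,6-dihydro-1,2-dioxin-3-yl}ethan-1-ol F1. The C3=C4 bond is then gone, and TEMPO/PhI(OAc)2 oxidation of F1 gives the acid. The fallback comes back to the route at 19, here isolated, which is carried through the iodine and tin stages of step 10 to 21.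

Step 10 (key cascade). Ene reactions can erode the [4+2], and the in-flask iodine and tin stages can fail on the crude dioxene. The fallback closes the lactone by oxymercuration–demercuration instead of iodolactonisation and stannane reduction. It sets out from 19, isolated after the photo-oxygenation (the two dioxene diastereomers are separated there). Hg(OCOCF3)2 in CH2Cl2 at −20 °C gives the anti mercurilactone [(3R,4S,4aR,7aS)-3-((2R,4E)-5-bromo-2,4-dimethylpent-4-en-1-yl)-3,4a-dimethyl-6-oxohexahydrofuro[3,2-c][1,2]dioxin-4-yl]mercury trifluoroacetate F2. NaBH4 in THF/H2O at 0 °C then reduces F2 in the same flask, and the fallback comes back to the route at 21.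

Step 12 (Suzuki coupling on the peroxy-lactone). Aqueous base may open the lactone or trigger β-elimination of the peroxide, and electron-rich Pd(0) may attack the O–O bond. The fallback is a base-free Negishi coupling and sets out from 24. NaOMe then I2 (iododeboronation with retention) gives (E)-(3-iodobut-2-en-1-yl)benzene F3. t-BuLi at −78 °C gives (Z)-(4-phenylbut-2-en-2-yl)lithium F4, and ZnBr2 converts this to (E)-(4-phenylbut-2-en-2-yl)zinc bromide F5. Coupling of F5 with 21 (Pd(t-Bu3P)2, THF, rt) comes back to the route at 25.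

Further compounds
F1 | step 9 | 2-{(3S,6R)-6-[(2R,4E)-5-bromo-2,4-dimethylpent-4-en-1-yl]-4,6-dimethyl-3,6-dihydro-1,2-dioxin-3-yl}ethan-1-ol | Br/C=C(\C)C[C@@H](C)C[C@]1(C)C=C(C)[C@H](CCO)OO1
F2 | step 10 | [(3R,4S,4aR,7aS)-3-((2R,4E)-5-bromo-2,4-dimethylpent-4-en-1-yl)-3,4a-dimethyl-6-oxohexahydrofuro[3,2-c][1,2]dioxin-4-yl]mercury trifluoroacetate | Br/C=C(\C)C[C@@H](C)C[C@]1(C)[C@@H]([Hg]OC(=O)C(F)(F)F)[C@]2(C)OC(=O)C[C@@H]2OO1
F3 | step 12 | (E)-(3-iodobut-2-en-1-yl)benzene | C/C(I)=C\Cc1ccccc1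
F4 | step 12 | (Z)-(4-phenylbut-2-en-2-yl)lithium | C/C([Li])=C\Cc1ccccc1
F5 | step 12 | (E)-(4-phenylbut-2-en-2-yl)zinc bromide | C/C([Zn]Br)=C\Cc1ccccc1
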